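Green flattens at 60.0% of its substrate and red heads for 85.4% on the same partner charge, so green loses more on the way.

| flask | substrate | partner | target | time |
|---|---|---|---|---|
| green | 0.500 M | 1.50 M |  |  |
| violet | 0.500 M | 2.20 M |  |  |
| red | 1.00 M | 1.50 M |  |  |
| amber | 0.500 M | 1.50 M | 0.250 M | 4.5 h |

| run | time / h | [target] / M |
|---|---|---|
| green run | 0.75 | 0.138 |
| green run | 1.5 | 0.219 |
| green run | 2.2 | 0.256 |
| green run | 3.0 | 0.278 |
| green run | 3.8 | 0.290 |
| green run | 4.5 | 0.289 |
| violet run | 0.75 | 0.134 |
| violet run | 1.5 | 0.186 |
| violet run | 2.2 | 0.209 |
| violet run | 3.0 | 0.225 |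
| violet run | 3.8 | 0.203 |
| violet run | 4.5 | 0.216 |
| red run | 0.75 | 0.307 |
| red run | 1.5 | 0.502 |
| red run | 2.2 | 0.632 |
| red run | 3.0 | 0.709 |
| red run | 3.8 | 0.759 |
| red run | 4.5 | 0.788 |

(standard deviation of a reading: 0.005 M)

- reaction order in [substrate] at the outset, round the charge of the green run, defined at two percent of the substrate turned into target (one fixed amount of target, the same in the runs compared)
- reaction order in [partner] at the outset, round the charge of the green run, defined at two percent of the substrate turned into target
- target in the amber run at 4.5 h, as a share of the substrate charged

- Overall: substrate + partner -> target.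
- Constant volume, constant temperature.
- "The second partner" is partner.
- An order is taken over about fifteen percent of the charge, up and down.
- A share of target counts the target that was charged too.

By charge substrate is the limiting reagent in green and in red . We write the share of substrate turned into target as x = (a/λ)(1 − e^{−λt}), with a making rate a, a loss rate b, and λ = a + b. The start and the readings at 1.5 h and 3.0 h are equally spaced, so they give λ and the plateau a/λ in closed form. We get λ = 0.874 h⁻¹ in green and 0.591 h⁻¹ in red. So a is 0.524 h⁻¹ in green and 0.505 h⁻¹ in red, about the same. The loss rate is 0.350 h⁻¹ in green, and the loss rate b, the part of λ beyond a, is 0.0861 h⁻¹ in red.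

We take b to follow the partner spare after the substrate's share: 1000 mM in green, 500 mM in red. If charged target claims partner too, amber has 750 mM spare, and the line between the two runs gives b = 0.218 h⁻¹. Amber then makes 68.1% of its substrate. Supposing charged target is lost at b, it keeps the equivalent of 18.7%, so our reckoning is 86.9%.

The forecast differs: orders 1 and 0.15, and amber at 107%. Its ground: “Target doesn't appear to poison anything”.

    substrate + partner → intermediate (11.63 M⁻¹ h⁻¹)
    intermediate → target (0.6264 h⁻¹)
    partner → lost reagent (0.4320 h⁻¹)
    target + partner → side product (0.5724 M⁻¹ h⁻¹)

Amber ends at 85.5% of the substrate charged, charged target counted, and the outset orders are 0.69 in substrate and 0.34 in partner. In amber the intermediate went on to target with rate constant 0.626 h⁻¹ while partner was lost with rate constant 0.432 h⁻¹ and target met partner in the side-product step. Red, with b = 0.0861 h⁻¹, reaches half its substrate at 1.49 h on this curve, and the flask shows 1.44 h.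

(The earlier runs and the new flask stem from a simulated flask for an exercise.)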